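## Retrosynthetic overview

1. The last bond is C15–C16: Stille coupling of the ring A vinylstannane 12 with the ring B (E)-vinyl iodide 29.
2. 29 comes from tricyclic ketal 27: C1–C2 is added to the C7 oxocarbenium ion, then the tetrahydropyran is opened by β-fragmentation (retro-oxa-Michael, the counterpart of the Grob opening of ring A in iridal biosynthesis), which releases the 3-hydroxypropyl arm and the Z-enal.
3. Ring B (step 13): epoxide-triggered cation–π cyclisation of epoxy alcohol 24, C6 of a dihydropyran onto C11 of a Sharpless-derived tetrasubstituted epoxide; this one step sets C6, C10 and C11.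
4. Ring A (step 5): HgX+-triggered cation–olefin cyclisation of the isopropenyl β-keto ester 7 (C18–C23 bond), the laboratory counterpart of the methylation-triggered closure; C22 comes from a copper-catalysed SN2' alkylation.
5. Order of ring formation: ring A (step 5), then ring B (step 13); the two fragments are joined in step 16.

Assumption: atoms are numbered as in the iridals (C1 = CHO, C2 = its α-carbon, C3–C5 = hydroxypropyl arm with C3 the carbinol carbon, C6–C11 = ring B, C26 = CH2OH on C11, C12–C17 = chain, C18–C23 = ring A); the target is read from the SMILES as (2Z,6R,10S,11S,14E,16E,18R,22S); the hand of ligand L in step 2 is chosen so that (S)-5 is formed (both hands are equally available).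

## Route

Step 1
Reactants: 1 (E)-2-methylbut-2-en-1-ol
Product: 2 (E)-1-chloro-2-methylbut-2-ene
Conditions: N-chlorosuccinimide, Me2S, CH2Cl2, −20 → 0 °C
Reagents that add atoms: N-chlorosuccinimide, ClN1C(=O)CCC1=O
Why: Corey–Kim chlorination displaces the alkoxysulfonium ion by chloride in an SN2 reaction at the primary carbon, so there is no allylic shift and the (E)-alkene is kept.

Step 2
Reactants: 2 (E)-1-chloro-2-methylbut-2-ene; 3 2-(2-bromoethyl)-1,3-dioxolane
Product: 5 2-[(3S)-3,4-dimethylpent-4-en-1-yl]-1,3-dioxolane, via [2-(1,3-dioxolan-2-yl)ethyl]magnesium bromide 4 (not isolated)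
Conditions: 3, Mg, THF, 25 °C; then added slowly to 2, Cu(O2C-2-thienyl) (CuTC, 3 mol %), enantiopure phosphoramidite L from BINOL and bis(1-phenylethyl)amine (3.3 mol %; all-like diastereomer, in the hand that gives (S)-5), CH2Cl2, −78 °C
Reagents that add atoms: none
Why: Copper-catalysed asymmetric SN2' allylic alkylation (Alexakis type) delivers the alkyl group to the γ-carbon of the trisubstituted allylic chloride, the chiral copper complex selecting one alkene face and so setting the CH(CH3) centre (future C22) as S next to the new isopropenyl group.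

Step 3
Reactants: 5 2-[(3S)-3,4-dimethylpent-4-en-1-yl]-1,3-dioxolane
Product: 6 (4S)-4,5-dimethylhex-5-enal
Conditions: 1 M HCl, THF, 25 °C
Reagents that add atoms: water, O
Why: Acid-catalysed acetal hydrolysis frees the aldehyde; dilute acid does not protonate the 1,1-disubstituted alkene, so the adjacent stereocentre is safe.

Step 4
Reactants: 6 (4S)-4,5-dimethylhex-5-enal
Product: 7 ethyl (6S)-6,7-dimethyl-3-oxooct-7-enoate
Conditions: ethyl diazoacetate, SnCl2 (10 mol %), CH2Cl2, 25 °C
Reagents that add atoms: ethyl diazoacetate, CCOC(=O)C=[N+]=[N-]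
Why: Roskamp homologation (Lewis-acid addition of the diazo ester to the aldehyde, then 1,2-hydride shift with loss of N2) gives the β-keto ester directly without touching the alkene or the remote stereocentre.

Step 5
Reactants: 7 ethyl (6S)-6,7-dimethyl-3-oxooct-7-enoate
Product: 9 ethyl (1S,3S)-2,2,3-trimethyl-6-oxocyclohexane-1-carboxylate, via chloromercurio keto ester 8 (not isolated)
Conditions: Hg(OTf)2·PhNMe2 (1.2 equiv), MeNO2, −20 °C; aq. NaCl; then Bu3SnH, THF, 0 °C
Reagents that add atoms: none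
Why: In this mercury-induced cation–olefin cyclisation (Nishizawa type) divalent mercury adds to the CH2 end of the isopropenyl group and the bridged mercurinium ion is opened at its tertiary carbon (C23) by the enol carbon (C18) through a chair with the C22 methyl equatorial, so no free cation and no 1,2-hydride shift can scramble C22; radical demercuration turns CH2HgCl into the second geminal methyl, and the epimerisable ester carbon settles cis (diequatorial) to the C22 methyl.

Step 6
Reactants: 9 ethyl (1S,3S)-2,2,3-trimethyl-6-oxocyclohexane-1-carboxylate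
Product: 10 ethyl (1R,3S)-2,2,3-trimethyl-6-methylidenecyclohexane-1-carboxylate
Conditions: Ph3PCH3Br, KOtBu (3 equiv each), toluene, 80 °C
Reagents that add atoms: methyltriphenylphosphonium bromide, C[P+](c1ccccc1)(c1ccccc1)c1ccccc1.[Br-]
Why: Wittig methylenation converts the ring ketone (not the ester) into the exocyclic methylene of the γ-irone ring, as in known γ-cyclogeranate syntheses; the cis (diequatorial) ester is the thermodynamic epimer and the minor trans isomer is removed by chromatography.

Step 7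
Reactants: 10 ethyl (1R,3S)-2,2,3-trimethyl-6-methylidenecyclohexane-1-carboxylate
Product: 11 (1R,3S)-2,2,3-trimethyl-6-methylidenecyclohexane-1-carbaldehyde
Conditions: iBu2AlH (1.1 equiv), CH2Cl2, −78 °C; aq. KNa tartrate
Reagents that add atoms: none
Why: Partial ester reduction stops at the aldehyde because the hindered aluminium hemiacetal is stable at −78 °C; the aldehyde is used at once, cold and without base, to avoid epimerisation or conjugation.

Step 8
Reactants: 11 (1R,3S)-2,2,3-trimethyl-6-methylidenecyclohexane-1-carbaldehyde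
Product: 12 tributyl{(E)-2-[(1R,3S)-2,2,3-trimethyl-6-methylidenecyclohexyl]ethenyl}stannane
Conditions: Bu3SnCHBr2 (2 equiv), CrCl2 (8 equiv), LiI, THF/DMF, 25 °C
Reagents that add atoms: (dibromomethyl)tributylstannane, CCCC[Sn](CCCC)(CCCC)C(Br)Br
Why: Hodgson's chromium-mediated stannyl olefination (a Takai-type reaction through a geminal dichromium species) gives the (E)-vinylstannane under non-basic conditions, so the α-stereocentre C18 is not epimerised.

Step 9
Reactants: 13 but-2-yn-1-ol; 14 5-bromopent-2-yne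
Product: 17 (2Z)-3-iodo-2-(pent-3-yn-1-yl)but-2-en-1-ol, via pent-3-yn-1-ylmagnesium bromide 15 (not isolated), via alkenylmagnesium chelate 16 (not isolated)
Conditions: 14, Mg, THF; 13, i-PrMgCl (1.0 equiv), THF, 0 °C; then 15 (1.5 equiv), CuI (10 mol %), 0 → 40 °C; I2, −20 °C
Reagents that add atoms: iodine, [I][I]
Why: Copper-catalysed anti-carbomagnesiation of the propargylic alkoxide (Duboudin–Fallis) puts the alkyl group on the carbon next to CH2O and magnesium on the distal carbon, held cis to CH2O in a five-membered chelate; iodinolysis with retention fixes the geometry of the future C10=C11 alkene.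

Step 10
Reactants: 18 3,4-dihydro-2H-pyran
Product: 21 6-ethenyl-3,4-dihydro-2H-pyran, via 6-lithio-3,4-dihydro-2H-pyran 19 (not isolated), via dihydropyranylzinc chloride 20 (not isolated)
Conditions: t-BuLi, THF/pentane, −78 → 0 °C; ZnCl2; bromoethene, Pd(PPh3)4 (3 mol %), 25 °C
Reagents that add atoms: bromoethene, C=CBr
Why: α-Lithiation of the cyclic enol ether, transmetalation to zinc and Negishi coupling with bromoethene install the two-carbon link (C8, C9) on the enol ether carbon (C7).

Step 11
Reactants: 21 6-ethenyl-3,4-dihydro-2H-pyran; 17 (2Z)-3-iodo-2-(pent-3-yn-1-yl)but-2-en-1-ol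
Product: 23 (2Z)-5-(3,4-dihydro-2H-pyran-6-yl)-3-methyl-2-(pent-3-yn-1-yl)pent-2-en-1-ol, via B-alkyl-9-BBN 22 (not isolated)
Conditions: 21, 9-BBN-H (1.05 equiv), THF, 0 → 25 °C; then 17, PdCl2(dppf) (5 mol %), AsPh3, Cs2CO3, DMF/H2O, 25 °C
Reagents that add atoms: none
Why: 9-BBN adds anti-Markovnikov to the terminal vinyl group only, and B-alkyl Suzuki–Miyaura coupling with the vinyl iodide proceeds with retention, giving the tetrasubstituted alkene with C9 cis to CH2OH.

Step 12
Reactants: 23 (2Z)-5-(3,4-dihydro-2H-pyran-6-yl)-3-methyl-2-(pent-3-yn-1-yl)pent-2-en-1-ol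
Product: 24 [(2R,3S)-3-[2-(3,4-dihydro-2H-pyran-6-yl)ethyl]-3-methyl-2-(pent-3-yn-1-yl)oxiran-2-yl]methanol
Conditions: Ti(OiPr)4 (10 mol %), D-(−)-diethyl tartrate (12 mol %), t-BuOOH, 4 Å sieves, CH2Cl2, −25 °C; NaOH/brine work-up
Reagents that add atoms: tert-butyl hydroperoxide, CC(C)(C)OO
Why: Sharpless asymmetric epoxidation is directed by the allylic hydroxyl, so the enol ether and alkyne are not touched; D-(−)-tartrate delivers oxygen to the face that gives C11 = R and C10 = S, and syn addition to the defined alkene fixes their relative configuration.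

Step 13
Reactants: 24 [(2R,3S)-3-[2-(3,4-dihydro-2H-pyran-6-yl)ethyl]-3-methyl-2-(pent-3-yn-1-yl)oxiran-2-yl]methanol
Product: 25 pentynyl tricyclic ketal (6S,7R,10S,11S)
Conditions: Et2AlCl (2.2 equiv), CH2Cl2 (0.01 M), −78 → −30 °C; aq. KNa tartrate
Reagents that add atoms: none
Why: Proposed new method: Et2AlCl turns the primary hydroxyl into an aluminium alkoxide that holds the Lewis acid on the epoxide oxygen; the enol ether carbon C6 can reach only C11 anti to a breaking C–O bond through a six-membered chair (attack at C10 would be a five-membered endo closure), so the C6–C11 bond forms with inversion at C11 and retention at C10; the dihydropyran ring forces C5 trans to C8, hence equatorial, which fixes C6, and the C7 oxocarbenium ion is trapped by the axial CH2O–Al arm as a bicyclic ketal; the closest known reaction type is the Lewis-acid epoxide-initiated cation–π cyclisation terminated by enol ethers or furans, itself modelled on the epoxide-triggered A/B closure of oxidosqualene.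

Step 14
Reactants: 25 pentynyl tricyclic ketal (6S,7R,10S,11S)
Product: 27 (E)-iodoalkenyl tricyclic ketal (6S,7R,10S,11S), via alkenylzirconocene chloride 26 (not isolated)
Conditions: Cp2Zr(H)Cl (3 equiv), THF, 25 → 40 °C; I2, 0 °C
Reagents that add atoms: iodine, [I][I]
Why: Hydrozirconation adds Zr–H syn across the methyl alkyne (the only unsaturation left) and equilibrates zirconium to the less hindered methyl-bearing carbon C15; iodinolysis with retention gives the (E)-2-iodoalkene.

Step 15
Reactants: 27 (E)-iodoalkenyl tricyclic ketal (6S,7R,10S,11S)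
Product: 29 (2Z)-2-[(2R,3S,4S)-4-hydroxy-3-(hydroxymethyl)-2-(3-hydroxypropyl)-3-[(3E)-4-iodopent-3-en-1-yl]-4-methylcyclohexylidene]propanal, via β-alkoxy aldehyde 28 (not isolated)
Conditions: (Z)-CH3CH=CHOSiMe3 (3 equiv), Me3SiOTf (20 mol %), CH2Cl2, −78 → −40 °C; then DBU, 0 → 25 °C; aq. citric acid
Reagents that add atoms: (Z)-trimethyl(prop-1-en-1-yloxy)silane, C/C=C\O[Si](C)(C)C
Why: Mukaiyama-type addition of the enol silane to the oxocarbenium ion released from the bicyclic ketal forms the C7–C2 bond, and E1cB retro-oxa-Michael elimination then opens the remaining C7–O bond to give the tetrasubstituted enal and the free hydroxypropyl arm; the Z isomer is expected to be favoured because the planar CHO, not the methyl, sits syn to the more substituted C6 (allylic 1,3-strain), and C6, C10 and C11 are not touched.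

Step 16
Reactants: 29 (2Z)-2-[(2R,3S,4S)-4-hydroxy-3-(hydroxymethyl)-2-(3-hydroxypropyl)-3-[(3E)-4-iodopent-3-en-1-yl]-4-methylcyclohexylidene]propanal; 12 tributyl{(E)-2-[(1R,3S)-2,2,3-trimethyl-6-methylidenecyclohexyl]ethenyl}stannane
Product: 30 target CNP0149035.1
Conditions: Pd2(dba)3 (5 mol %), AsPh3 (20 mol %), CuI (10 mol %), NMP, 25 °C, dark
Reagents that add atoms: none
Why: Stille coupling joins the two sp2 carbons with retention of both alkene geometries under neutral conditions that tolerate the free hydroxyls and the enal, giving the (14E,16E)-diene.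

## Compound list

1 | (E)-2-methylbut-2-en-1-ol | C/C=C(\C)CO | starting material
2 | (E)-1-chloro-2-methylbut-2-ene | C/C=C(\C)CCl | intermediate
3 | 2-(2-bromoethyl)-1,3-dioxolane | BrCCC1OCCO1 | starting material
4 | [2-(1,3-dioxolan-2-yl)ethyl]magnesium bromide | Br[Mg]CCC1OCCO1 | intermediate
5 | 2-[(3S)-3,4-dimethylpent-4-en-1-yl]-1,3-dioxolane | C=C(C)[C@@H](C)CCC1OCCO1 | intermediate
6 | (4S)-4,5-dimethylhex-5-enal | C=C(C)[C@@H](C)CCC=O | intermediate
7 | ethyl (6S)-6,7-dimethyl-3-oxooct-7-enoate | CCOC(=O)CC(=O)CC[C@H](C)C(C)=C | intermediate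
8 | ethyl (3S)-2-[(chloromercurio)methyl]-2,3-dimethyl-6-oxocyclohexane-1-carboxylate (mixture at C1 and C2) | CCOC(=O)C1C(=O)CC[C@H](C)C1(C)C[Hg]Cl | intermediate
9 | ethyl (1S,3S)-2,2,3-trimethyl-6-oxocyclohexane-1-carboxylate (ester cis to the 3-methyl) | O=C1CC[C@H](C)C(C)(C)[C@@H]1C(=O)OCC | intermediate
10 | ethyl (1R,3S)-2,2,3-trimethyl-6-methylidenecyclohexane-1-carboxylate | C=C1CC[C@H](C)C(C)(C)[C@@H]1C(=O)OCC | intermediate
11 | (1R,3S)-2,2,3-trimethyl-6-methylidenecyclohexane-1-carbaldehyde | C=C1CC[C@H](C)C(C)(C)[C@@H]1C=O | intermediate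
12 | tributyl{(E)-2-[(1R,3S)-2,2,3-trimethyl-6-methylidenecyclohexyl]ethenyl}stannane | C=C1CC[C@H](C)C(C)(C)[C@@H]1/C=C/[Sn](CCCC)(CCCC)CCCC | intermediate
13 | but-2-yn-1-ol | CC#CCO | starting material
14 | 5-bromopent-2-yne | CC#CCCBr | starting material
15 | pent-3-yn-1-ylmagnesium bromide | CC#CCC[Mg]Br | intermediate
16 | chloromagnesium (2Z)-3-(bromomagnesio)-2-(pent-3-yn-1-yl)but-2-en-1-olate (five-membered chelate, Mg cis to CH2O) | CC#CCC/C(CO[Mg]Cl)=C(\C)[Mg]Br | intermediate
17 | (2Z)-3-iodo-2-(pent-3-yn-1-yl)but-2-en-1-ol | CC#CCC/C(CO)=C(\C)I | intermediate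
18 | 3,4-dihydro-2H-pyran | C1CC=COC1 | starting material
19 | 6-lithio-3,4-dihydro-2H-pyran | [Li]C1=CCCCO1 | intermediate
20 | chloro(3,4-dihydro-2H-pyran-6-yl)zinc | Cl[Zn]C1=CCCCO1 | intermediate
21 | 6-ethenyl-3,4-dihydro-2H-pyran | C=CC1=CCCCO1 | intermediate
22 | 9-[2-(3,4-dihydro-2H-pyran-6-yl)ethyl]-9-borabicyclo[3.3.1]nonane | O1CCCC=C1CCB2C3CCCC2CCC3 | intermediate
23 | (2Z)-5-(3,4-dihydro-2H-pyran-6-yl)-3-methyl-2-(pent-3-yn-1-yl)pent-2-en-1-ol | CC#CCC/C(CO)=C(\C)CCC1=CCCCO1 | intermediate
24 | [(2R,3S)-3-[2-(3,4-dihydro-2H-pyran-6-yl)ethyl]-3-methyl-2-(pent-3-yn-1-yl)oxiran-2-yl]methanol (C11 = R, C10 = S) | CC#CCC[C@]1(CO)O[C@@]1(C)CCC1=CCCCO1 | intermediate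
25 | pentynyl tricyclic ketal (6S,7R,10S,11S): cyclohexane ring B (C6–C11) trans-fused at C6–C7 to a tetrahydropyran (C7–O–C3H2–C4H2–C5H2–C6) and bridged by C11–C26H2–O–C7; OH and CH3 on C10; CH2CH2C≡CCH3 on C11 | CC#CCC[C@@]1(CO2)[C@@H]3CCCO[C@]23CC[C@]1(C)O | intermediate
26 | alkenylzirconocene chloride of 25 (Zr on C15, syn to H14; tertiary oxygen as zirconocene alkoxide) | C/C(=C\CC[C@@]1(CO2)[C@@H]3CCCO[C@]23CC[C@]1(C)O[Zr](Cl)(C4C=CC=C4)C5C=CC=C5)[Zr](Cl)(C6C=CC=C6)C7C=CC=C7 | intermediate
27 | (E)-iodoalkenyl tricyclic ketal (6S,7R,10S,11S): as 25 with CH2CH2CH=C(CH3)I on C11 | I/C(C)=C/CC[C@@]1(CO2)[C@@H]3CCCO[C@]23CC[C@]1(C)O | intermediate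
28 | β-alkoxy aldehyde: C7 carries CH(CH3)CHO and the tetrahydropyran oxygen; C26–O–SiMe3 (mixture at C2 and C7) | I/C(C)=C/CC[C@@]1(CO[Si](C)(C)C)[C@@H]2CCCOC2(C(C)C=O)CC[C@]1(C)O | intermediate
29 | (2Z)-2-[(2R,3S,4S)-4-hydroxy-3-(hydroxymethyl)-2-(3-hydroxypropyl)-3-[(3E)-4-iodopent-3-en-1-yl]-4-methylcyclohexylidene]propanal | I/C(C)=C/CC[C@@]1(CO)[C@H](CCCO)/C(=C(/C)C=O)CC[C@]1(C)O | intermediate
30 | (2Z)-2-[(2R,3S,4S)-4-hydroxy-3-(hydroxymethyl)-2-(3-hydroxypropyl)-4-methyl-3-{(3E,5E)-4-methyl-6-[(1R,3S)-2,2,3-trimethyl-6-methylidenecyclohexyl]hexa-3,5-dien-1-yl}cyclohexylidene]propanal | C=C1CC[C@H](C)C(C)(C)[C@@H]1/C=C/C(C)=C/CC[C@@]1(CO)[C@H](CCCO)/C(=C(/C)C=O)CC[C@]1(C)O | target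

## Step count and risks

Total step count: 16. Longest linear sequence: 9 steps (steps 1–8, then 16); the ring B branch from 13 to 30 is 7 steps.

Steps most likely to fail:

1. Step 13 (ring B cyclisation). Risk: C11 carries the electron-withdrawing CH2O group, so the epoxide may ionise at C10 and rearrange (1,2-shift to a ketone) instead of being attacked at C11. Fallback: make C11 allylic so that its C–O bond ionises first. It sets out from 13: anti-carbomagnesiation with CH2=CHMgBr (THF, reflux) and iodinolysis give (2Z)-2-ethenyl-3-iodobut-2-en-1-ol F1; Suzuki coupling with borane 22 gives (2Z)-5-(3,4-dihydro-2H-pyran-6-yl)-2-ethenyl-3-methylpent-2-en-1-ol F2; epoxidation as in step 12 gives the vinyl epoxy alcohol [(2R,3S)-3-[2-(3,4-dihydro-2H-pyran-6-yl)ethyl]-2-ethenyl-3-methyloxiran-2-yl]methanol F3; Et2AlCl gives the 11-ethenyl tricyclic ketal F4; hydroboration of the vinyl group with 9-BBN-H and Suzuki coupling at the CH–I end of (E)-1,2-diiodoprop-1-ene bring the route back at 27.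

2. Step 15 (C7–C2 bond and enal geometry). Risk: the addition at the hindered C7 may be slow and the elimination may give E/Z mixtures. Fallback: build the enal by 1,3-oxidative transposition instead. It sets out from 27: HS(CH2)3SH and BF3·OEt2 open the ketal to the dithiane triol F5; Et3SiOTf and 2,6-lutidine give the tris(triethylsilyl) ether F6; MeI and CaCO3 in aqueous MeCN free the C7 ketone F7; CH2=C(CH3)MgBr with CeCl3 at −78 °C gives the tertiary isopropenyl carbinol F8; pyridinium chlorochromate [C5H5NH][CrO3Cl] effects the Babler–Dauben transposition (methyl eclipsing the less hindered C8 in the chair) to the silylated Z-enal F9; HF·pyridine brings the route back at 29.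

3. Step 5 (ring A cyclisation). Risk: mercury may be captured by the enol oxygen or at the α-carbon instead of triggering C-cyclisation. Fallback: selenium-triggered carbocyclisation. It sets out from 7: N-(phenylselanyl)phthalimide and SnCl4 in CH2Cl2 (−78 → 25 °C; SnCl4 isomerises any O-cyclised material to the carbocycle through the bridged seleniranium ion) give ethyl (3S)-2,3-dimethyl-6-oxo-2-[(phenylselanyl)methyl]cyclohexane-1-carboxylate F10; Bu3SnH with AIBN in toluene at 80 °C removes selenium and brings the route back at 9.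

Further compounds

F1 | step 13 | (2Z)-2-ethenyl-3-iodobut-2-en-1-ol | C=C/C(CO)=C(\C)I
F2 | step 13 | (2Z)-5-(3,4-dihydro-2H-pyran-6-yl)-2-ethenyl-3-methylpent-2-en-1-ol | C=C/C(CO)=C(\C)CCC1=CCCCO1
F3 | step 13 | [(2R,3S)-3-[2-(3,4-dihydro-2H-pyran-6-yl)ethyl]-2-ethenyl-3-methyloxiran-2-yl]methanol | C=C[C@]1(CO)O[C@@]1(C)CCC1=CCCCO1
F4 | step 13 | 11-ethenyl tricyclic ketal (as 25 with CH=CH2 on C11) | C=C[C@@]1(CO2)[C@@H]3CCCO[C@]23CC[C@]1(C)O
F5 | step 15 | C7 1,3-dithiane triol (ring B with free C3–OH, C26–OH, C10–OH and the iodopentenyl chain) | I/C(C)=C/CC[C@@]1(CO)[C@H](CCCO)C2(SCCCS2)CC[C@]1(C)O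
F6 | step 15 | tris(triethylsilyl) ether of F5 | I/C(C)=C/CC[C@@]1(CO[Si](CC)(CC)CC)[C@H](CCCO[Si](CC)(CC)CC)C2(SCCCS2)CC[C@]1(C)O[Si](CC)(CC)CC
F7 | step 15 | C7 ketone tris(triethylsilyl) ether | I/C(C)=C/CC[C@@]1(CO[Si](CC)(CC)CC)[C@H](CCCO[Si](CC)(CC)CC)C(=O)CC[C@]1(C)O[Si](CC)(CC)CC
F8 | step 15 | C7 isopropenyl carbinol tris(triethylsilyl) ether (mixture at C7) | I/C(C)=C/CC[C@@]1(CO[Si](CC)(CC)CC)[C@H](CCCO[Si](CC)(CC)CC)C(O)(C(C)=C)CC[C@]1(C)O[Si](CC)(CC)CC
F9 | step 15 | tris(triethylsilyl) ether of 29 | I/C(C)=C/CC[C@@]1(CO[Si](CC)(CC)CC)[C@H](CCCO[Si](CC)(CC)CC)/C(=C(/C)C=O)CC[C@]1(C)O[Si](CC)(CC)CC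
F10 | step 5 | ethyl (3S)-2,3-dimethyl-6-oxo-2-[(phenylselanyl)methyl]cyclohexane-1-carboxylate (mixture at C1 and C2) | CCOC(=O)C1C(=O)CC[C@H](C)C1(C)C[Se]c1ccccc1
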